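A small charge can hold crystals back: the 0.0450 M of catalyst, charged as D, can bind E as E.G, and bound E is not free E.

X 0.45 M; Q 1.00 equiv; D 10 mol%; time 15 s; volume of the second phase over the first 2.0

- how much E and E.G and L together there is at 15 s, in percent of the X charged
- the change that raises the amount of E and E.G and L together at 15 s, in percent of the X charged most ("none" if none brings more than 2 percentage points) (dawn / midnight / autumn / none)
- amount of E and E.G and L together at 15 s, in percent of the X charged, after autumn

- dawn: doubling the amount of Q, all else as stated
- midnight: doubling the dissolution coefficient of step 3, all else as stated
- autumn: doubling the solubility in step 3, all else as stated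

- for E the E.G and L are counted in
- in the second phase: Q, Z; everything else is in the first
- charges count per volume of the first phase; a concentration in a rate is the amount of a species over the volume of its own phase; every rate counts per litre of the first phase
- as a solid, counted per litre of solution: L
- run time (flask): 15 s

    X + G → E + D (k1 = 1.10 M⁻¹ s⁻¹)
    D + Q ⇌ G + Z (K2 = 0.48, k2 = 7.16 M⁻¹ s⁻¹)
    L ⇌ E, rate k3*(cs3 - [E]) while solid is left; crystals form when [E] > cs3 (cs3 = 0.18 M, k3 = 0.403 s⁻¹)
    E + G ⇌ E.G (K4 = 134 M⁻¹, k4 = 1.24 M⁻¹ s⁻¹)

Can L form by 15 s? Crystals need free E above the solubility 0.18 M, which takes 40.0% of the X charged. I go round once more. At that free E, E.G stands 24.1 times over G, so I count the catalyst as bound and add its whole charge. Part of it may stand as D, so this mark is a high one. This gives 50.0%, the yield of E, E.G and L together at which free E meets the solubility with the catalyst bound. It is my crystal threshold.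

Does the flask get there? With the whole catalyst as G and X at its charge, step 1 gives 74.3% in 15 s. That is above the threshold, so I put the threshold back in as a supposed end state. Then Z and Q stand about equal, and step 2 holds G over D near 0.48, a G share of about 32.4%. The mean share is 66.2% and the mean X is 75.0% of its charge. The second round gives 36.9%, below the threshold, so the supposition fails. I hold 36.9% as a high estimate, since the catalyst starts as D and E.G takes up G. Without crystals, step 3 stays idle, so midnight and autumn should leave the yield alone, and dawn remains to try.

The forecast says 28%, dawn and 28%. Its yield is lower than my estimate, and its ground for the choice is that “extra Q is the only change that clearly helps”.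

The simulation gives 26.7%, with dawn best at 4.3 percentage points, and 26.7% after autumn.

At 15.0 s the half-life of X by step 1 is 58 s, longer than the run, and 73% of X remains unbound. The yield of 26.7% lies under the threshold of 50.0%, L is 0%, and the low solubility makes no difference. Left until 150 s, the same flask reaches 50.7%, past the threshold, with 84.9% of the catalyst as E.G and L at 2.01%.

The numbers of this flask were chosen freely; the result is computed.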